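Ring B (C1'–C6', with oxygen on C2', C4' and C6') is bonded to C3 of ring C beside the C4 carbonyl, and C2 is a bare CH held by O1. This is a chalcone skeleton whose aryl group has moved from the β- to the α-carbon, and the three donor oxygens make ring B a good migrating group.
Retrosynthetic cuts, in order: the C3'–CH2 bond of the prenyl chain (bromine takes its place), then C3–C1' and O1–C2 together (ring C opens to a 2'-hydroxychalcone), then the chalcone Cα=Cβ bond (aldol condensation).
Forward: rings A and B are bought as arenes and protected, the three-carbon bridge joins them, ring C closes during the oxidative aryl shift, benzyl is exchanged for acetyl, and the prenyl chain is coupled on last.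
Stereochemistry: the target has no stereocentre and no stereogenic olefin. The E-olefin of the chalcone and the racemic centre of the acetal intermediate both vanish when ring C aromatises.

Key step: step 5

Assumption: 4-bromo-3,5-dimethoxyphenol 1 is taken as a catalogue compound, and rotation about the C3–C1' axis is treated as free because the target structure defines no axial configuration.

Step 1
Reactants: 1 4-bromo-3,5-dimethoxyphenol
Product: 2 3-bromo-6-hydroxy-2,4-dimethoxybenzaldehyde
Conditions: MgCl2, Et3N, (CH2O)n, MeCN, reflux; then 1 M HCl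
Reagents that add atoms: paraformaldehyde (reacts as formaldehyde), C=O
Why: Casnati–Skattebøl ortho-formylation, in which the magnesium phenoxide delivers formaldehyde to the ortho carbon through a chelate and a second formaldehyde takes up hydride from the benzylic alkoxide, while the two ortho sites are equivalent and the para site is blocked by bromine, so only one aldehyde can form.

Step 2
Reactants: 2 3-bromo-6-hydroxy-2,4-dimethoxybenzaldehyde; 3 benzyl bromide
Product: 4 6-(benzyloxy)-3-bromo-2,4-dimethoxybenzaldehyde
Conditions: BnBr, K2CO3, DMF, 60 °C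
Reagents that add atoms: benzyl bromide 3, BrCc1ccccc1
Why: Williamson ether synthesis on the only acidic OH, with gentle heating to overcome its hydrogen bond to the formyl group, and with nothing else in the molecule open to alkylation.

Step 3
Reactants: 5 2,4,6-trihydroxyacetophenone; 3 benzyl bromide
Product: 6 1-[2,4-bis(benzyloxy)-6-hydroxyphenyl]ethan-1-one
Conditions: BnBr (2.1 equiv), K2CO3, DMF, rt to 50 °C
Reagents that add atoms: benzyl bromide 3, BrCc1ccccc1
Why: Williamson ether synthesis that should stop at the diether, because once one ortho oxygen is alkylated the last OH is locked in a strong hydrogen bond to the acetyl carbonyl and is the poorest nucleophile.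

Step 4
Reactants: 4 6-(benzyloxy)-3-bromo-2,4-dimethoxybenzaldehyde; 6 1-[2,4-bis(benzyloxy)-6-hydroxyphenyl]ethan-1-one
Product: 7 (E)-1-[2,4-bis(benzyloxy)-6-hydroxyphenyl]-3-[6-(benzyloxy)-3-bromo-2,4-dimethoxyphenyl]prop-2-en-1-one
Conditions: KOH, EtOH/THF, rt; then 1 M HCl
Reagents that add atoms: none
Why: Claisen–Schmidt condensation in which the methyl ketone enolate adds to the non-enolisable aldehyde 4, E1cB loss of hydroxide gives the conjugated E-enone under thermodynamic control, and the product rests in strong base as the open-chain phenoxide.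

Step 5
Reactants: 7 (E)-1-[2,4-bis(benzyloxy)-6-hydroxyphenyl]-3-[6-(benzyloxy)-3-bromo-2,4-dimethoxyphenyl]prop-2-en-1-one
Product: 9 5,7-bis(benzyloxy)-3-[6-(benzyloxy)-3-bromo-2,4-dimethoxyphenyl]-4H-chromen-4-one, via dimethyl acetal 8 (not isolated)
Conditions: Tl(NO3)3·3H2O (1.1 equiv), MeOH/CH2Cl2, rt, dark; TlNO3 filtered off; then 10% aq HCl, reflux
Reagents that add atoms: methanol, CO (its two methoxy groups stand in 8 only and leave again before 9)
Why: Tl(NO3)3 and methanol add across the enone olefin (methoxy on the benzylic β-carbon, trivalent thallium on the α-carbon); as the weak C–Tl bond ionises and thallium departs in the monovalent state, ring B bridges as a phenonium ion and lands on the α-carbon (C3–C1'), and the β-oxocarbenium ion left behind takes up a second methanol to give acetal 8. This is the known Tl(NO3)3-mediated oxidative 1,2-aryl migration of 2'-hydroxychalcones to isoflavones, the laboratory counterpart of the biosynthetic aryl shift. Dilute HCl re-ionises the acetal, the ring-A phenol adds to the oxocarbenium carbon in a 6-exo-trig closure (O1–C2), and loss of the second methanol makes ring C aromatic. The only stereocentre formed, the α-carbon of 8, is racemic and becomes the sp2 carbon C3 of 9, so nothing has to be controlled. The aryl shift must outrun aurone formation and oxidation or nitration of the rings, which is secured by the high migratory aptitude that the C2', C4' and C6' oxygens give ring B, by the single free CH left on the brominated ring B, and by using close to one equivalent of oxidant. Ring closure must also go through the right oxygen, which the benzyl ether on O6' secures by leaving the ring-A OH as the only nucleophile for the acetal carbon and so shutting off the benzofuran path.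

Step 6
Reactants: 9 5,7-bis(benzyloxy)-3-[6-(benzyloxy)-3-bromo-2,4-dimethoxyphenyl]-4H-chromen-4-one
Product: 10 3-(3-bromo-6-hydroxy-2,4-dimethoxyphenyl)-5,7-dihydroxy-4H-chromen-4-one
Conditions: BCl3, pentamethylbenzene, CH2Cl2, −78 °C; then H2O
Reagents that add atoms: none
Why: Lewis-acid cleavage of aryl benzyl ethers with a Friedel–Crafts cation trap, which runs at −78 °C where the aryl methyl ethers and the C–Br bond should stay untouched, whereas hydrogenolysis would also take out the bromine.

Step 7
Reactants: 10 3-(3-bromo-6-hydroxy-2,4-dimethoxyphenyl)-5,7-dihydroxy-4H-chromen-4-one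
Product: 11 3-[6-(acetyloxy)-3-bromo-2,4-dimethoxyphenyl]-4-oxo-4H-chromene-5,7-diyl diacetate
Conditions: Ac2O, pyridine, DMAP (cat.), rt
Reagents that add atoms: acetic anhydride, CC(=O)OC(C)=O
Why: DMAP-catalysed O-acylation of all three phenols (the chelated C5–OH included), which removes the protons that would quench an organozinc reagent, lowers the electron density of ring B para to bromine, and installs groups that can later be removed without harm to an olefin.

Step 8
Reactants: 11 3-[6-(acetyloxy)-3-bromo-2,4-dimethoxyphenyl]-4-oxo-4H-chromene-5,7-diyl diacetate; 12 1-bromo-3-methylbut-2-ene (prenyl bromide)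
Product: 14 3-[6-(acetyloxy)-2,4-dimethoxy-3-(3-methylbut-2-en-1-yl)phenyl]-4-oxo-4H-chromene-5,7-diyl diacetate, via prenylzinc bromide 13 (not isolated)
Conditions: 12, Zn dust, LiCl, THF, 0 °C; the solution then added slowly to 11, Pd(OAc)2 (cat.), CPhos [2-dicyclohexylphosphino-2',6'-bis(dimethylamino)biphenyl] (cat.), THF, rt
Reagents that add atoms: 1-bromo-3-methylbut-2-ene 12, CC(C)=CCBr; zinc, [Zn] (held in 13 only)
Why: Negishi cross-coupling in which zerovalent palladium carrying the bulky biaryl phosphine inserts into the hindered C3'–Br bond, transmetalation and fast reductive elimination at the unsubstituted allyl terminus give the linear prenyl arene, slow addition keeps the allylic zinc reagent too dilute to attack ring C, and any acetate it removes would be cleaved in the next step anyway.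

Step 9
Reactants: 14 3-[6-(acetyloxy)-2,4-dimethoxy-3-(3-methylbut-2-en-1-yl)phenyl]-4-oxo-4H-chromene-5,7-diyl diacetate
Product: 15 5,7-dihydroxy-3-[6-hydroxy-2,4-dimethoxy-3-(3-methylbut-2-en-1-yl)phenyl]-4H-chromen-4-one (target)
Conditions: K2CO3, MeOH, 0 °C to rt, argon; then 1 M HCl to pH 5
Reagents that add atoms: none
Why: Base-mediated transesterification (methanolysis) of the three reactive aryl acetates, mild enough to spare ring C, the methyl ethers and the prenyl olefin, which sits between two methoxy groups and has no neighbouring OH to cyclise onto.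

Compound list
1 | 4-bromo-3,5-dimethoxyphenol | COc1cc(O)cc(OC)c1Br | starting material
2 | 3-bromo-6-hydroxy-2,4-dimethoxybenzaldehyde | O=Cc1c(O)cc(OC)c(Br)c1OC | intermediate
3 | benzyl bromide | BrCc1ccccc1 | starting material
4 | 6-(benzyloxy)-3-bromo-2,4-dimethoxybenzaldehyde | O=Cc1c(OCc2ccccc2)cc(OC)c(Br)c1OC | intermediate
5 | 2,4,6-trihydroxyacetophenone | CC(=O)c1c(O)cc(O)cc1O | starting material
6 | 1-[2,4-bis(benzyloxy)-6-hydroxyphenyl]ethan-1-one | CC(=O)c1c(O)cc(OCc2ccccc2)cc1OCc1ccccc1 | intermediate
7 | (E)-1-[2,4-bis(benzyloxy)-6-hydroxyphenyl]-3-[6-(benzyloxy)-3-bromo-2,4-dimethoxyphenyl]prop-2-en-1-one | O=C(/C=C/c1c(OCc2ccccc2)cc(OC)c(Br)c1OC)c1c(O)cc(OCc2ccccc2)cc1OCc1ccccc1 | intermediate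
8 | 1-[2,4-bis(benzyloxy)-6-hydroxyphenyl]-2-[6-(benzyloxy)-3-bromo-2,4-dimethoxyphenyl]-3,3-dimethoxypropan-1-one (racemic, not isolated) | COC(OC)C(C(=O)c1c(O)cc(OCc2ccccc2)cc1OCc1ccccc1)c1c(OCc2ccccc2)cc(OC)c(Br)c1OC | intermediate
9 | 5,7-bis(benzyloxy)-3-[6-(benzyloxy)-3-bromo-2,4-dimethoxyphenyl]-4H-chromen-4-one | O=c1c(-c2c(OCc3ccccc3)cc(OC)c(Br)c2OC)coc2cc(OCc3ccccc3)cc(OCc3ccccc3)c12 | intermediate
10 | 3-(3-bromo-6-hydroxy-2,4-dimethoxyphenyl)-5,7-dihydroxy-4H-chromen-4-one | O=c1c(-c2c(O)cc(OC)c(Br)c2OC)coc2cc(O)cc(O)c12 | intermediate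
11 | 3-[6-(acetyloxy)-3-bromo-2,4-dimethoxyphenyl]-4-oxo-4H-chromene-5,7-diyl diacetate | CC(=O)Oc1cc(OC(C)=O)c2c(=O)c(-c3c(OC(C)=O)cc(OC)c(Br)c3OC)coc2c1 | intermediate
12 | 1-bromo-3-methylbut-2-ene (prenyl bromide) | CC(C)=CCBr | starting material
13 | (3-methylbut-2-en-1-yl)zinc bromide (prenylzinc bromide, not isolated) | CC(C)=CC[Zn]Br | intermediate
14 | 3-[6-(acetyloxy)-2,4-dimethoxy-3-(3-methylbut-2-en-1-yl)phenyl]-4-oxo-4H-chromene-5,7-diyl diacetate | CC(=O)Oc1cc(OC(C)=O)c2c(=O)c(-c3c(OC(C)=O)cc(OC)c(CC=C(C)C)c3OC)coc2c1 | intermediate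
15 | 5,7-dihydroxy-3-[6-hydroxy-2,4-dimethoxy-3-(3-methylbut-2-en-1-yl)phenyl]-4H-chromen-4-one | COc1cc(O)c(-c2coc3cc(O)cc(O)c3c2=O)c(OC)c1CC=C(C)C | target

Total step count: 9. Longest linear sequence: 8 (steps 1, 2, 4, 5, 6, 7, 8, 9). Step 3 is the one-step side branch.

Steps most likely to fail

Step 5. Oxidation or nitration of the very electron-rich rings, or attack of the ring-A phenol on the thallated α-carbon (the aurone path), may compete with the aryl shift. The acid released may also close the chalcone to a flavanone before the oxidant engages the olefin. The fallback sets out from 7 and reverses the order of events. Ring C is closed first by base-catalysed oxa-Michael addition (NaOAc, EtOH, reflux) to give racemic 5,7-bis(benzyloxy)-2-[6-(benzyloxy)-3-bromo-2,4-dimethoxyphenyl]-2,3-dihydro-4H-chromen-4-one F1. Ring B is then moved from C2 to C3 with trivalent iodine (PhI(OH)OTs, MeCN, reflux): the enol is iodinated at C3, ring B shifts as iodobenzene leaves with support from the O1 lone pair, and proton loss aromatises ring C. This known flavanone-to-isoflavone aryl shift returns to the route at 9.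

Step 8. Slow oxidative addition at a bromide flanked by two methoxy groups would give the allylic zinc reagent time to add to ring C or strip the acetates, and some coupling through the substituted allyl terminus may leak through. The fallback sets out from 11 and builds the chain in two neutral operations. Stille coupling with allyltributylstannane (Pd[P(t-Bu)3]2, dioxane, 90 °C) uses a partner that is not nucleophilic towards carbonyls and poses no terminus question. It should give 3-[6-(acetyloxy)-2,4-dimethoxy-3-(prop-2-en-1-yl)phenyl]-4-oxo-4H-chromene-5,7-diyl diacetate F2. Olefin cross-metathesis with excess 2-methyl-2-butene (second-generation Grubbs catalyst, RuCl2(=CHPh)(PCy3)(H2IMes), CH2Cl2, 40 °C) then converts allyl into prenyl and rejoins the route at 14.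

Step 4. The aldol addition may stall because the enolate has to form next to a phenoxide and the aldehyde is both hindered and strongly donor-substituted, and the product may drain into the flavanone by oxa-Michael closure. The fallback sets out from 6 and masks the chelated phenol (NaH, MOMCl, DMF, 0 °C) as 1-[2,4-bis(benzyloxy)-6-(methoxymethoxy)phenyl]ethan-1-one F3. Its singly charged enolate condenses with 4 (KOH, EtOH/THF, rt) to give (E)-1-[2,4-bis(benzyloxy)-6-(methoxymethoxy)phenyl]-3-[6-(benzyloxy)-3-bromo-2,4-dimethoxyphenyl]prop-2-en-1-one F4, which has no free oxygen nucleophile for ring closure. Brief treatment with HCl in MeOH at rt removes the methoxymethyl group and returns to the route at 7.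

Further compounds
F1 | step 5 | 5,7-bis(benzyloxy)-2-[6-(benzyloxy)-3-bromo-2,4-dimethoxyphenyl]-2,3-dihydro-4H-chromen-4-one (racemic) | O=C1CC(c2c(OCc3ccccc3)cc(OC)c(Br)c2OC)Oc2cc(OCc3ccccc3)cc(OCc3ccccc3)c12
F2 | step 8 | 3-[6-(acetyloxy)-2,4-dimethoxy-3-(prop-2-en-1-yl)phenyl]-4-oxo-4H-chromene-5,7-diyl diacetate | C=CCc1c(OC)cc(OC(C)=O)c(-c2coc3cc(OC(C)=O)cc(OC(C)=O)c3c2=O)c1OC
F3 | step 4 | 1-[2,4-bis(benzyloxy)-6-(methoxymethoxy)phenyl]ethan-1-one | CC(=O)c1c(OCOC)cc(OCc2ccccc2)cc1OCc1ccccc1
F4 | step 4 | (E)-1-[2,4-bis(benzyloxy)-6-(methoxymethoxy)phenyl]-3-[6-(benzyloxy)-3-bromo-2,4-dimethoxyphenyl]prop-2-en-1-one | O=C(/C=C/c1c(OCc2ccccc2)cc(OC)c(Br)c1OC)c1c(OCOC)cc(OCc2ccccc2)cc1OCc1ccccc1
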